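**Retrosynthetic overview**
- The target is an acacetin unit joined through C6 to C3' of a 5-hydroxy-7,4'-dimethoxyflavone. The second chromone is cut last: debenzylation, iodine-mediated C–O closure of a 2'-hydroxychalcone, and aldol disconnection to an aryl aldehyde and a mono-benzylated acetophenone.
- The strategy rests on the benzo ring of the acacetin half (C4a, C5-OH, C6-aryl, C7-OH, C8-H, C8a). Its aryl-bearing C6 lies between the two hydroxylated carbons C5 and C7, which is the pattern of an arylacetate α-carbon between two ester-derived carbonyl carbons.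
- That ring is cut at C5–C6 and C7–C8 into a 2-methyl-4-pyranone-3-carboxylate (supplying O1, C2–C4, C4a, C5, C8, C8a) and a methyl arylacetate (supplying C6 and C7).
- The pyranone comes from methyl acetoacetate and an arylpropioloyl chloride (C-acylation, 6-endo closure). The arylacetate comes from methyl 2-methoxyphenylacetate by para-formylation and acetalization.
- Ring order: pyranone (later ring C of the acacetin half), then its benzo ring by annulation, then the second pyranone ring.

Key step: step 5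

Assumption: methyl 2-(2-methoxyphenyl)acetate is bought as such, and the tricarbonyl compounds 4 and 9 are drawn as keto tautomers although they should exist largely as enols.

**Route**

Step 1
Reactants: 1 3-(4-methoxyphenyl)prop-2-ynoic acid; 2 methyl acetoacetate
Product: 4 methyl 2-acetyl-5-(4-methoxyphenyl)-3-oxopent-4-ynoate, via 3-(4-methoxyphenyl)prop-2-ynoyl chloride 3 (not isolated)
Conditions: (COCl)2, DMF (cat.), CH2Cl2, 0 °C to rt, evaporate; then 2, MgCl2, pyridine, CH2Cl2, 0 °C to rt; 1 M HCl work-up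
Reagents that add atoms: none
Why: Acylation of the magnesium chelate of a β-keto ester by an acid chloride takes place on carbon (soft-enolization C-acylation), and the alkynoyl chloride has no α-hydrogen, so ketene formation cannot compete.

Step 2
Reactants: 4 methyl 2-acetyl-5-(4-methoxyphenyl)-3-oxopent-4-ynoate
Product: 5 methyl 6-(4-methoxyphenyl)-2-methyl-4-oxo-4H-pyran-3-carboxylate
Conditions: TfOH (10 mol %), CH2Cl2, 0 °C to rt
Reagents that add atoms: none
Why: Brønsted-acid activation of the ynone lets the acetyl enol oxygen add to the β-alkyne carbon in a 6-endo-dig oxa-Michael cycloisomerization, the classical closure of 2-acyl enol ynones to 4-pyranones.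

Step 3
Reactants: 6 methyl 2-(2-methoxyphenyl)acetate
Product: 7 methyl 2-(5-formyl-2-methoxyphenyl)acetate
Conditions: Cl2CHOMe, TiCl4, CH2Cl2, −10 to 0 °C; ice water
Reagents that add atoms: dichloromethyl methyl ether COC(Cl)Cl; water O
Why: Rieche formylation is an electrophilic aromatic substitution directed by the methoxy group, whose ortho position is the more hindered one, so the formyl group should enter para to it at C5.

Step 4
Reactants: 7 methyl 2-(5-formyl-2-methoxyphenyl)acetate
Product: 8 methyl 2-[5-(1,3-dioxolan-2-yl)-2-methoxyphenyl]acetate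
Conditions: HOCH2CH2OH, p-TsOH·H2O (cat.), toluene, reflux, Dean–Stark
Reagents that add atoms: ethylene glycol OCCO
Why: Acid-catalysed acetalization with azeotropic removal of water masks the aldehyde, which would otherwise be attacked by the enolates of the next step.

Step 5
Reactants: 5 methyl 6-(4-methoxyphenyl)-2-methyl-4-oxo-4H-pyran-3-carboxylate; 8 methyl 2-[5-(1,3-dioxolan-2-yl)-2-methoxyphenyl]acetate
Product: 10 6-[5-(1,3-dioxolan-2-yl)-2-methoxyphenyl]-5,7-dihydroxy-2-(4-methoxyphenyl)-4H-chromen-4-one, via 2-(3-aryl-2-oxopropyl)pyranone ester 9 (not isolated)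
Conditions: 5 (2 equiv) added to LiN(i-Pr)2 (2.1 equiv), THF, −78 °C; 8 (1 equiv), −78 °C to rt; then KOt-Bu (3 equiv), rt to 50 °C; AcOH quench, 0 °C
Reagents that add atoms: none
Why: Proposed new method: deprotonation of the C2 methyl group of 5 (vinylogous to both the C4 ketone and the C3 ester) gives a dienolate that is no longer a Michael acceptor and should be acylated at its exocyclic carbon by the ester of 8 to give ketone 9 (C7–C8); alkoxide-mediated proton exchange then lets the benzylic enolate of 9 attack the neighbouring C3 ester in a 6-exo-trig Claisen (Dieckmann-type) closure (C5–C6), and loss of the second methanol with tautomerization gives the aromatic 5,7-bis-phenoxide. The closest known reactions are the acylation of ortho-toluate anions by esters followed by Claisen closure to naphthalene-1,3-diols and the γ-acylation of lithiated 2-methyl-4-pyranones; a pyranone ester as donor for a chromone benzo ring is the extension. The opposite order of events (arylacetate enolate on the pyranone ester first, methyl anion closing second) would lead to the same compound, so the outcome does not depend on which bond forms first. No stereocentre is formed. The step needs cross-condensation to win over self-condensation of 8 and over enol-lactone formation by O-acylation; both of these are reversible under alkoxide whereas aromatization is not, so the bis-phenoxide should act as the sink. It also needs the aryl group at C6 and not C8, which is fixed by the substrate because the ring oxygen is already in place and the arylacetate carbon can only end between the two carbonyl-derived carbons C5 and C7.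

Step 6
Reactants: 10 6-[5-(1,3-dioxolan-2-yl)-2-methoxyphenyl]-5,7-dihydroxy-2-(4-methoxyphenyl)-4H-chromen-4-one
Product: 11 7-(benzyloxy)-6-[5-(1,3-dioxolan-2-yl)-2-methoxyphenyl]-5-hydroxy-2-(4-methoxyphenyl)-4H-chromen-4-one
Conditions: BnBr (1.1 equiv), K2CO3, acetone, reflux
Reagents that add atoms: benzyl bromide BrCc1ccccc1
Why: Williamson etherification takes the more acidic, unchelated 7-hydroxyl, while the 5-hydroxyl is held in a hydrogen bond to the C4 carbonyl and stays free.

Step 7
Reactants: 11 7-(benzyloxy)-6-[5-(1,3-dioxolan-2-yl)-2-methoxyphenyl]-5-hydroxy-2-(4-methoxyphenyl)-4H-chromen-4-one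
Product: 12 3-[7-(benzyloxy)-5-hydroxy-2-(4-methoxyphenyl)-4-oxo-4H-chromen-6-yl]-4-methoxybenzaldehyde
Conditions: 1 M HCl, THF, rt
Reagents that add atoms: water O
Why: Dilute aqueous acid hydrolyses the aryl dioxolane through its oxocarbenium ion, and the benzyl ether, the methyl ethers and the chromone are stable to it.

Step 8
Reactants: 13 1-(2,6-dihydroxy-4-methoxyphenyl)ethan-1-one
Product: 14 1-[2-(benzyloxy)-6-hydroxy-4-methoxyphenyl]ethan-1-one
Conditions: BnBr (1.0 equiv), K2CO3, acetone, reflux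
Reagents that add atoms: benzyl bromide BrCc1ccccc1
Why: Mono-Williamson etherification: once the first ether has formed, the remaining hydroxyl is locked in a hydrogen bond to the acetyl carbonyl and should react much more slowly.

Step 9
Reactants: 12 3-[7-(benzyloxy)-5-hydroxy-2-(4-methoxyphenyl)-4-oxo-4H-chromen-6-yl]-4-methoxybenzaldehyde; 14 1-[2-(benzyloxy)-6-hydroxy-4-methoxyphenyl]ethan-1-one
Product: 15 (E)-1-[2-(benzyloxy)-6-hydroxy-4-methoxyphenyl]-3-{3-[7-(benzyloxy)-5-hydroxy-2-(4-methoxyphenyl)-4-oxo-4H-chromen-6-yl]-4-methoxyphenyl}prop-2-en-1-one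
Conditions: KOH (aq), EtOH–THF, rt
Reagents that add atoms: none
Why: Claisen–Schmidt aldol condensation of the acetophenone enolate with the non-enolizable aldehyde, followed by E1cB loss of water, should give the thermodynamically favoured E enone, while the 5-hydroxychromone is present as its phenoxide and is thereby shielded from hydroxide.

Step 10
Reactants: 15 (E)-1-[2-(benzyloxy)-6-hydroxy-4-methoxyphenyl]-3-{3-[7-(benzyloxy)-5-hydroxy-2-(4-methoxyphenyl)-4-oxo-4H-chromen-6-yl]-4-methoxyphenyl}prop-2-en-1-one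
Product: 17 5-(benzyloxy)-2-{3-[7-(benzyloxy)-5-hydroxy-2-(4-methoxyphenyl)-4-oxo-4H-chromen-6-yl]-4-methoxyphenyl}-7-methoxy-4H-chromen-4-one, via racemic flavanone 16 (not isolated)
Conditions: I2 (10 mol %), DMSO, 130 °C
Reagents that add atoms: none
Why: Oxa-Michael closure of the free 6'-hydroxyl gives the flavanone, which iodine dehydrogenates by α-iodination and loss of HI while DMSO reoxidizes HI to I2 (iodine-catalysed oxidative cyclization of 2'-hydroxychalcones).

Step 11
Reactants: 17 5-(benzyloxy)-2-{3-[7-(benzyloxy)-5-hydroxy-2-(4-methoxyphenyl)-4-oxo-4H-chromen-6-yl]-4-methoxyphenyl}-7-methoxy-4H-chromen-4-one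
Product: 18 5,7-dihydroxy-6-[5-(5-hydroxy-7-methoxy-4-oxo-4H-chromen-2-yl)-2-methoxyphenyl]-2-(4-methoxyphenyl)-4H-chromen-4-one
Conditions: H2 (1 atm), Pd/C (10 %), THF–MeOH, rt
Reagents that add atoms: none
Why: Hydrogenolysis of the two benzyl aryl ethers over Pd/C should leave the aryl methyl ethers and the aryl-conjugated C2–C3 double bonds of both chromones untouched at ambient temperature and pressure.

**Compound list**
1 | 3-(4-methoxyphenyl)prop-2-ynoic acid | COc1ccc(C#CC(=O)O)cc1 | starting material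
2 | methyl acetoacetate (methyl 3-oxobutanoate) | CC(=O)CC(=O)OC | starting material
3 | 3-(4-methoxyphenyl)prop-2-ynoyl chloride | COc1ccc(C#CC(=O)Cl)cc1 | intermediate (not isolated)
4 | methyl 2-acetyl-5-(4-methoxyphenyl)-3-oxopent-4-ynoate | COC(=O)C(C(C)=O)C(=O)C#Cc1ccc(OC)cc1 | intermediate
5 | methyl 6-(4-methoxyphenyl)-2-methyl-4-oxo-4H-pyran-3-carboxylate | COC(=O)c1c(C)oc(-c2ccc(OC)cc2)cc1=O | intermediate
6 | methyl 2-(2-methoxyphenyl)acetate | COC(=O)Cc1ccccc1OC | starting material
7 | methyl 2-(5-formyl-2-methoxyphenyl)acetate | COC(=O)Cc1cc(C=O)ccc1OC | intermediate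
8 | methyl 2-[5-(1,3-dioxolan-2-yl)-2-methoxyphenyl]acetate | COC(=O)Cc1cc(C2OCCO2)ccc1OC | intermediate
9 | methyl 2-{3-[5-(1,3-dioxolan-2-yl)-2-methoxyphenyl]-2-oxopropyl}-6-(4-methoxyphenyl)-4-oxo-4H-pyran-3-carboxylate | COC(=O)c1c(CC(=O)Cc2cc(C3OCCO3)ccc2OC)oc(-c2ccc(OC)cc2)cc1=O | intermediate (not isolated)
10 | 6-[5-(1,3-dioxolan-2-yl)-2-methoxyphenyl]-5,7-dihydroxy-2-(4-methoxyphenyl)-4H-chromen-4-one | COc1ccc(-c2cc(=O)c3c(O)c(-c4cc(C5OCCO5)ccc4OC)c(O)cc3o2)cc1 | intermediate
11 | 7-(benzyloxy)-6-[5-(1,3-dioxolan-2-yl)-2-methoxyphenyl]-5-hydroxy-2-(4-methoxyphenyl)-4H-chromen-4-one | COc1ccc(-c2cc(=O)c3c(O)c(-c4cc(C5OCCO5)ccc4OC)c(OCc4ccccc4)cc3o2)cc1 | intermediate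
12 | 3-[7-(benzyloxy)-5-hydroxy-2-(4-methoxyphenyl)-4-oxo-4H-chromen-6-yl]-4-methoxybenzaldehyde | COc1ccc(-c2cc(=O)c3c(O)c(-c4cc(C=O)ccc4OC)c(OCc4ccccc4)cc3o2)cc1 | intermediate
13 | 1-(2,6-dihydroxy-4-methoxyphenyl)ethan-1-one (2',6'-dihydroxy-4'-methoxyacetophenone) | CC(=O)c1c(O)cc(OC)cc1O | starting material
14 | 1-[2-(benzyloxy)-6-hydroxy-4-methoxyphenyl]ethan-1-one | CC(=O)c1c(O)cc(OC)cc1OCc1ccccc1 | intermediate
15 | (E)-1-[2-(benzyloxy)-6-hydroxy-4-methoxyphenyl]-3-{3-[7-(benzyloxy)-5-hydroxy-2-(4-methoxyphenyl)-4-oxo-4H-chromen-6-yl]-4-methoxyphenyl}prop-2-en-1-one | COc1ccc(-c2cc(=O)c3c(O)c(-c4cc(/C=C/C(=O)c5c(O)cc(OC)cc5OCc5ccccc5)ccc4OC)c(OCc4ccccc4)cc3o2)cc1 | intermediate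
16 | 5-(benzyloxy)-2-{3-[7-(benzyloxy)-5-hydroxy-2-(4-methoxyphenyl)-4-oxo-4H-chromen-6-yl]-4-methoxyphenyl}-7-methoxy-2,3-dihydro-4H-chromen-4-one (racemic at C2) | COc1ccc(-c2cc(=O)c3c(O)c(-c4cc(C5CC(=O)c6c(OCc7ccccc7)cc(OC)cc6O5)ccc4OC)c(OCc4ccccc4)cc3o2)cc1 | intermediate (not isolated)
17 | 5-(benzyloxy)-2-{3-[7-(benzyloxy)-5-hydroxy-2-(4-methoxyphenyl)-4-oxo-4H-chromen-6-yl]-4-methoxyphenyl}-7-methoxy-4H-chromen-4-one | COc1ccc(-c2cc(=O)c3c(O)c(-c4cc(-c5cc(=O)c6c(OCc7ccccc7)cc(OC)cc6o5)ccc4OC)c(OCc4ccccc4)cc3o2)cc1 | intermediate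
18 | 5,7-dihydroxy-6-[5-(5-hydroxy-7-methoxy-4-oxo-4H-chromen-2-yl)-2-methoxyphenyl]-2-(4-methoxyphenyl)-4H-chromen-4-one (CNP0281098.0) | COc1ccc(-c2cc(=O)c3c(O)c(-c4cc(-c5cc(=O)c6c(O)cc(OC)cc6o5)ccc4OC)c(O)cc3o2)cc1 | target

**Count**
Total steps: 11. Longest linear sequence: 8 steps (1, 2, 5, 6, 7, 9, 10, 11; the branch 3, 4, 5, 6, 7, 9, 10, 11 is equally long).

**Steps most likely to fail**

Step 5 (bears the new-method label). The intermolecular acylation of the stabilized dienolate may be slow, so that proton transfer to the arylacetate and its self-condensation take over. The closure may also stall at the ketone stage or divert to O-acylation, and neutral pyranone may be lost to conjugate addition and ring opening. The fallback uses known chemistry, sets out from 14 and comes back at 17. It no longer builds the acacetin benzo ring but makes the C6–C3' biaryl bond by Suzuki–Miyaura coupling.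
- Compound 14 and commercial 3-bromo-4-methoxybenzaldehyde are condensed (KOH, EtOH, rt) to (E)-1-[2-(benzyloxy)-6-hydroxy-4-methoxyphenyl]-3-(3-bromo-4-methoxyphenyl)prop-2-en-1-one F1.
- This is cyclized oxidatively (I2 cat., DMSO, 130 °C) to 5-(benzyloxy)-2-(3-bromo-4-methoxyphenyl)-7-methoxy-4H-chromen-4-one F2.
- Miyaura borylation (B2pin2, Pd(dppf)Cl2, KOAc, 1,4-dioxane, 90 °C) gives 5-(benzyloxy)-7-methoxy-2-[4-methoxy-3-(4,4,5,5-tetramethyl-1,3,2-dioxaborolan-2-yl)phenyl]-4H-chromen-4-one F3.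
- Separately, commercial acacetin is benzylated at O7 (BnBr, K2CO3, acetone) to 7-(benzyloxy)-5-hydroxy-2-(4-methoxyphenyl)-4H-chromen-4-one F4.
- Iodination ortho to the free 5-hydroxyl (BnNMe3 ICl2, CaCO3, CH2Cl2–MeOH, rt) gives 7-(benzyloxy)-5-hydroxy-6-iodo-2-(4-methoxyphenyl)-4H-chromen-4-one F5.
- Coupling of F3 with F5 (Pd(PPh3)4, K2CO3, DMF–H2O, 90 °C) should give 17, which is debenzylated as in step 11.

Step 9. Hydroxide may open the chromone ring already present, and the condensation may be slow because the phenoxide salts are poorly soluble, so that the aldehyde is lost to disproportionation. The fallback sets out from 12, uses 14 again and comes back at 17. It replaces the aldol logic by an acyl transfer (Baker–Venkataraman).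
- Aldehyde 12 is oxidized (NaClO2, NaH2PO4, 2-methyl-2-butene, t-BuOH–THF–H2O) to 3-[7-(benzyloxy)-5-hydroxy-2-(4-methoxyphenyl)-4-oxo-4H-chromen-6-yl]-4-methoxybenzoic acid F6.
- The acid is esterified with the free phenol of 14 (EDC·HCl, DMAP, CH2Cl2) to 2-acetyl-3-(benzyloxy)-5-methoxyphenyl 3-[7-(benzyloxy)-5-hydroxy-2-(4-methoxyphenyl)-4-oxo-4H-chromen-6-yl]-4-methoxybenzoate F7.
- Rearrangement (KOt-Bu, THF, rt) gives 1-[2-(benzyloxy)-6-hydroxy-4-methoxyphenyl]-3-{3-[7-(benzyloxy)-5-hydroxy-2-(4-methoxyphenyl)-4-oxo-4H-chromen-6-yl]-4-methoxyphenyl}propane-1,3-dione F8.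
- Cyclodehydration (p-TsOH, toluene, reflux) should give 17.

Step 2. The closure may run 5-exo to a furanone, or through the ester oxygen instead of the acetyl enol oxygen, and the ynone may oligomerize under acid. The fallback sets out from 4 and comes back at 5.
- Diethylamine is added to the ynone (Et2NH, EtOH, rt) to give the enaminone methyl 2-acetyl-5-(diethylamino)-5-(4-methoxyphenyl)-3-oxopent-4-enoate F9.
- In F9 the amine-bearing carbon is the only electrophilic site left, so warming in AcOH (80 °C) should close the six-membered ring by addition–elimination with loss of the amine and give 5.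

**Further compounds**
F1 | step 5 | (E)-1-[2-(benzyloxy)-6-hydroxy-4-methoxyphenyl]-3-(3-bromo-4-methoxyphenyl)prop-2-en-1-one | COc1ccc(/C=C/C(=O)c2c(O)cc(OC)cc2OCc2ccccc2)cc1Br
F2 | step 5 | 5-(benzyloxy)-2-(3-bromo-4-methoxyphenyl)-7-methoxy-4H-chromen-4-one | COc1ccc(-c2cc(=O)c3c(OCc4ccccc4)cc(OC)cc3o2)cc1Br
F3 | step 5 | 5-(benzyloxy)-7-methoxy-2-[4-methoxy-3-(4,4,5,5-tetramethyl-1,3,2-dioxaborolan-2-yl)phenyl]-4H-chromen-4-one | COc1ccc(-c2cc(=O)c3c(OCc4ccccc4)cc(OC)cc3o2)cc1B1OC(C)(C)C(C)(C)O1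
F4 | step 5 | 7-(benzyloxy)-5-hydroxy-2-(4-methoxyphenyl)-4H-chromen-4-one | COc1ccc(-c2cc(=O)c3c(O)cc(OCc4ccccc4)cc3o2)cc1
F5 | step 5 | 7-(benzyloxy)-5-hydroxy-6-iodo-2-(4-methoxyphenyl)-4H-chromen-4-one | COc1ccc(-c2cc(=O)c3c(O)c(I)c(OCc4ccccc4)cc3o2)cc1
F6 | step 9 | 3-[7-(benzyloxy)-5-hydroxy-2-(4-methoxyphenyl)-4-oxo-4H-chromen-6-yl]-4-methoxybenzoic acid | COc1ccc(-c2cc(=O)c3c(O)c(-c4cc(C(=O)O)ccc4OC)c(OCc4ccccc4)cc3o2)cc1
F7 | step 9 | 2-acetyl-3-(benzyloxy)-5-methoxyphenyl 3-[7-(benzyloxy)-5-hydroxy-2-(4-methoxyphenyl)-4-oxo-4H-chromen-6-yl]-4-methoxybenzoate | COc1ccc(-c2cc(=O)c3c(O)c(-c4cc(C(=O)Oc5cc(OC)cc(OCc6ccccc6)c5C(C)=O)ccc4OC)c(OCc4ccccc4)cc3o2)cc1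
F8 | step 9 | 1-[2-(benzyloxy)-6-hydroxy-4-methoxyphenyl]-3-{3-[7-(benzyloxy)-5-hydroxy-2-(4-methoxyphenyl)-4-oxo-4H-chromen-6-yl]-4-methoxyphenyl}propane-1,3-dione | COc1ccc(-c2cc(=O)c3c(O)c(-c4cc(C(=O)CC(=O)c5c(O)cc(OC)cc5OCc5ccccc5)ccc4OC)c(OCc4ccccc4)cc3o2)cc1
F9 | step 2 | methyl 2-acetyl-5-(diethylamino)-5-(4-methoxyphenyl)-3-oxopent-4-enoate (double-bond geometry not defined) | CCN(CC)C(=CC(=O)C(C(C)=O)C(=O)OC)c1ccc(OC)cc1
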